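**Plan**

- Labels follow the tetralin of the target: C1 diaryl methine, C2 and C3 carrying C9 and C9′, C4 benzylic CH2, C4a/C8a fusion carbons. Ring A is the oxygenated benzo ring, ring B the saturated ring, ring C the pendant 4-hydroxy-3-methoxyphenyl ring.
- Cuts: both CH2OH groups go back to a C2 aldehyde and a C3 nitromethyl group. Ring B is then opened at C1–C2 and C2–C3 together, which releases acetaldehyde (C2 + C9). Further back: C3–C9′ (Henry), C4a–C4 (ortho-allylation), C1–C1′ (aryl Grignard).
- Enabling feature: C2 lies between C1, which the para-hydroxyl of ring C can turn into a p-quinone methide carbon, and C3, the β-carbon of a nitroalkene C3=C9′. C2 can therefore be an aldehyde α-carbon that reacts twice as an enamine.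
- Forward: ring A aldehyde → allyl at C4a → ring C added at C1 → side chain cut and extended to the nitroalkene → ring B (the only ring made) closed in one flask → reduction, Nef reaction, reduction.
- Stereochemistry: C3 from the (R)-diphenylprolinol silyl ether catalyst in the Michael addition; C1 relayed from C3 through a chair-like closure; C2 by equilibration of the aldehyde to the all-trans (1R,2S,3S) array, then frozen by reduction.

Key step: step 10

Remark: C1 is formed racemic in step 4 and carried as an epimer mixture up to 18; this is immaterial because C1 becomes trigonal in quinone methide 21 before its configuration is set.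

Abbreviations: G = 2-{methoxy[3-methoxy-4-(methoxymethoxy)phenyl]methyl}-5,6-dimethoxy-4-(triisopropylsilyloxy)phenyl (ring A with its C1 appendage). G′ = the same group with the MOM ether replaced by the free phenol.

**Route**

Step 1
Reactants: 1 3-hydroxy-4,5-dimethoxybenzaldehyde
Product: 2 4,5-dimethoxy-3-(triisopropylsilyloxy)benzaldehyde
Conditions: TIPSCl, imidazole, DMF, rt
Reagents that add atoms: triisopropylsilyl chloride, CC(C)[Si](Cl)(C(C)C)C(C)C
Why: Imidazole-promoted silyl ether formation should be clean, and the bulky, non-coordinating TIPS group is chosen because it later keeps the base away from the ring carbon next to it.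

Step 2
Reactants: 2 4,5-dimethoxy-3-(triisopropylsilyloxy)benzaldehyde; 3 allyl bromide
Product: 6 2-allyl-3,4-dimethoxy-5-(triisopropylsilyloxy)benzaldehyde, via lithium amino alkoxide 4 (not isolated), via ring-lithiated amino alkoxide 5 (not isolated)
Conditions: LiN(Me)CH2CH2NMe2 (from the amine and n-BuLi), THF, −20 °C; n-BuLi (3 equiv), −20 °C; CuBr·SMe2 (10 mol %), 3 (excess), −78 °C → rt; aq HCl
Reagents that add atoms: none
Why: Directed ortho-metalation of an in situ α-amino alkoxide: the lithium amide masks the aldehyde, the alkoxide/amine arm and the neighbouring methoxy group jointly direct n-BuLi to the ring carbon between them (future C4a) while the site next to OTIPS is shielded, and copper-assisted allylation followed by acid hydrolysis should return the ortho-allyl aldehyde.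

Step 3
Reactants: 7 4-bromo-2-methoxyphenol
Product: 8 4-bromo-2-methoxy-1-(methoxymethoxy)benzene
Conditions: MOMCl, iPr2NEt, CH2Cl2, 0 °C → rt
Reagents that add atoms: chloromethyl methyl ether, COCCl
Why: Williamson-type O-alkylation gives a MOM acetal that survives Grignard formation, catalytic acid and weak base and is later removed by acidic methanolysis.

Step 4
Reactants: 8 4-bromo-2-methoxy-1-(methoxymethoxy)benzene; 6 2-allyl-3,4-dimethoxy-5-(triisopropylsilyloxy)benzaldehyde
Product: 10 rac-[2-allyl-3,4-dimethoxy-5-(triisopropylsilyloxy)phenyl][3-methoxy-4-(methoxymethoxy)phenyl]methanol, via arylmagnesium bromide 9 (not isolated)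
Conditions: Mg, THF, 40 °C; then 6, 0 °C → rt; aq NH4Cl
Reagents that add atoms: none
Why: Grignard formation and 1,2-addition to the aldehyde forge the C1–C1′ bond, and the racemic carbinol centre does not matter because it is erased later.

Step 5
Reactants: 10 rac-[2-allyl-3,4-dimethoxy-5-(triisopropylsilyloxy)phenyl][3-methoxy-4-(methoxymethoxy)phenyl]methanol
Product: 11 methyl ether of 10 (G-CH2CH=CH2)
Conditions: MeOH, CSA (5 mol %), 0 °C → rt; Et3N quench
Reagents that add atoms: methanol, CO
Why: Acid-catalysed SN1 etherification through the doubly aryl-stabilised benzhydryl cation caps the carbinol so that it can form neither a lactol with the coming aldehyde nor an oxa-Michael adduct with the nitroalkene, yet stays a leaving group that acid can expel; the MOM and TIPS aryl ethers should tolerate catalytic CSA.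

Step 6
Reactants: 11 methyl ether of 10 (G-CH2CH=CH2)
Product: 13 2-G-acetaldehyde, via diol 12 (not isolated)
Conditions: OsO4 (2 mol %), NaIO4 (4 equiv), 2,6-lutidine, 1,4-dioxane/H2O, rt
Reagents that add atoms: osmium tetroxide, O=[Os](=O)(=O)=O (oxygen carrier); sodium periodate, [Na+].[O-]I(=O)(=O)=O (ultimate oxygen source)
Why: Lemieux–Johnson oxidation (dihydroxylation, then periodate glycol cleavage, lutidine-buffered) should cut the terminal alkene to the arylacetaldehyde without attacking the electron-rich arenes that ozone would endanger.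

Step 7
Reactants: 13 2-G-acetaldehyde; 14 nitromethane
Product: 15 1-G-3-nitropropan-2-ol (diastereomer mixture)
Conditions: 14 (10 equiv), Et3N (0.3 equiv), THF, 0 °C → rt
Reagents that add atoms: none
Why: Henry (nitroaldol) addition under weak amine base should give the β-nitro alcohol, the large excess of nitromethane outrunning self-aldol of the enolisable aldehyde.

Step 8
Reactants: 15 1-G-3-nitropropan-2-ol
Product: 17 (E)-1-nitro-3-G-prop-1-ene, via mesylate 16 (not isolated)
Conditions: MsCl (1.3 equiv), Et3N (2.5 equiv), CH2Cl2, −40 → 0 °C; cold aq NH4Cl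
Reagents that add atoms: none
Why: Mesylation and E1cB elimination (nitroaldol dehydration) should give the conjugated (E)-nitroalkene, with low temperature, little excess base and a prompt quench meant to stop the double bond from shifting into conjugation with ring A.

Step 9
Reactants: 17 (E)-1-nitro-3-G-prop-1-ene
Product: 18 (E)-1-nitro-3-G′-prop-1-ene
Conditions: HCl (0.5 M) in MeOH, 35 °C
Reagents that add atoms: none
Why: Acid-catalysed acetal methanolysis removes the MOM group, and because the solvent is methanol any ionisation of the benzhydryl methyl ether is only a degenerate exchange, while the nitroalkene and the aryl TIPS ether are acid-stable.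

Step 10
Reactants: 18 (E)-1-nitro-3-G′-prop-1-ene; 19 acetaldehyde
Product: 22 (1R,2S,3S)-1-(4-hydroxy-3-methoxyphenyl)-5,6-dimethoxy-3-(nitromethyl)-7-(triisopropylsilyloxy)-1,2,3,4-tetrahydronaphthalene-2-carbaldehyde, via Michael adduct 20 (not isolated), via quinone methide 21 (not isolated)
Conditions: 19 (10 equiv), (R)-2-[diphenyl(trimethylsilyloxy)methyl]pyrrolidine (20 mol %), 1,4-dioxane, 10 °C → rt; excess 19 evaporated; then CH2Cl2 (0.02 M), CF3CO2H (40 mol %), 0 °C → rt
Reagents that add atoms: none
Why: The (R)-configured diarylprolinol silyl ether turns acetaldehyde into an enamine that adds to the nitroalkene β-carbon C3 (enamine Michael addition of acetaldehyde to a nitroalkene), giving (S)-20 while the benzhydryl methyl ether, which does not ionise without strong acid, stays latent. Once excess acetaldehyde is stripped, CF3CO2H ionises that ether with the help of the para-hydroxyl of ring C to the p-quinone methide 21, and the catalyst enamine of the new aldehyde attacks the methide carbon C1 in a 6-exo-trig closure of ring B that rearomatises ring C. The closest known reaction types are the aminocatalytic 1,6-addition of aldehydes to p-quinone methides and the SN1-type α-alkylation of aldehydes by acid-ionised benzhydrols, here run in the same flask after the Michael addition. C3 is set by the catalyst (the silyloxydiphenylmethyl group blocks one enamine face and the synclinal approach fixes the nitroalkene face; the sense is the one that gives the (R)-adduct from β-nitrostyrene, the descriptor becoming S here by a priority switch), C1 by a chair-like transition state with the C3 nitromethyl group and the quinone methide ring both equatorial, and C2 by epimerisation of the aldehyde through its enamine to the all-equatorial isomer. The step needs C2–C3 to form before C1 becomes electrophilic and needs the enamine carbon, not a nitronate or ring A, to capture C1: the substrate secures this because the quinone methide is masked as a methyl ether that only acid unlocks, because only the ring C phenol is free (the C7 oxygen is silylated), and because no nitronate exists in the acidic second stage. The weakly acidic phenol of 18 buffers the amine in the first stage, which should keep the nitroalkene from slipping into conjugation with ring A.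

Step 11
Reactants: 22 (1R,2S,3S)-tetralin-2-carbaldehyde
Product: 23 [(1R,2S,3S)-1-(4-hydroxy-3-methoxyphenyl)-5,6-dimethoxy-3-(nitromethyl)-7-(triisopropylsilyloxy)-1,2,3,4-tetrahydronaphthalen-2-yl]methanol
Conditions: NaBH4, MeOH/THF, −20 → 0 °C
Reagents that add atoms: none
Why: Chemoselective borohydride reduction of the aldehyde (nitro group inert) turns the epimerisable C2 centre into a fixed one bearing C9–OH.

Step 12
Reactants: 23 silyl-protected nitro alcohol
Product: 24 (5R,6S,7S)-5-(4-hydroxy-3-methoxyphenyl)-6-(hydroxymethyl)-3,4-dimethoxy-7-(nitromethyl)-5,6,7,8-tetrahydronaphthalen-2-ol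
Conditions: Bu4NF, THF, 0 °C; aq NH4Cl
Reagents that add atoms: none
Why: Fluoride-mediated desilylation frees the C7 phenol before the Nef step, so that the basic nitronate formation cannot give a mixture of silylated and desilylated material.

Step 13
Reactants: 24 bis-phenol nitro alcohol
Product: 26 trans-fused lactol of the C9′ aldehyde with the C9 hydroxyl (tetralin core 1R,2S,3S; anomer mixture), via sodium nitronate 25 (not isolated)
Conditions: NaOMe (3.3 equiv), MeOH, 0 °C; then TiCl3 (4.5 equiv), NH4OAc, H2O/THF, 0 °C → rt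
Reagents that add atoms: water, O
Why: Reductive Nef reaction: trivalent titanium reduces the nitronate to the imine, which hydrolyses to the C9′ aldehyde and is trapped at once by the C9 hydroxyl as the lactol, so the reducing, near-neutral medium spares the free phenols and the masked aldehyde has little chance to epimerise C3.

Step 14
Reactants: 26 trans-fused lactol
Product: 27 [(1R,2S,3S)-7-hydroxy-1-(4-hydroxy-3-methoxyphenyl)-5,6-dimethoxy-1,2,3,4-tetrahydronaphthalene-2,3-diyl]dimethanol (target)
Conditions: NaBH4, MeOH, 0 °C → rt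
Reagents that add atoms: none
Why: Borohydride reduction of the lactol through its open hydroxy-aldehyde form gives the diol, and C3 should hold because its substituent already sits in the favoured equatorial, trans arrangement.

**Compound list**

1 | 3-hydroxy-4,5-dimethoxybenzaldehyde | O=Cc1cc(O)c(OC)c(OC)c1 | starting material
2 | 4,5-dimethoxy-3-(triisopropylsilyloxy)benzaldehyde | O=Cc1cc(O[Si](C(C)C)(C(C)C)C(C)C)c(OC)c(OC)c1 | intermediate
3 | allyl bromide (3-bromoprop-1-ene) | C=CCBr | starting material
4 | lithium α-amino alkoxide from 2 and lithium [2-(dimethylamino)ethyl](methyl)amide (formed in the flask) | [Li]OC(N(C)CCN(C)C)c1cc(O[Si](C(C)C)(C(C)C)C(C)C)c(OC)c(OC)c1 | intermediate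
5 | 4 lithiated at the ring carbon between the masked formyl group and the methoxy group (formed in the flask) | [Li]OC(N(C)CCN(C)C)c1cc(O[Si](C(C)C)(C(C)C)C(C)C)c(OC)c(OC)c1[Li] | intermediate
6 | 2-allyl-3,4-dimethoxy-5-(triisopropylsilyloxy)benzaldehyde | O=Cc1cc(O[Si](C(C)C)(C(C)C)C(C)C)c(OC)c(OC)c1CC=C | intermediate
7 | 4-bromo-2-methoxyphenol | COc1cc(Br)ccc1O | starting material
8 | 4-bromo-2-methoxy-1-(methoxymethoxy)benzene | COCOc1ccc(Br)cc1OC | intermediate
9 | [3-methoxy-4-(methoxymethoxy)phenyl]magnesium bromide (formed in the flask) | COCOc1ccc([Mg]Br)cc1OC | intermediate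
10 | rac-[2-allyl-3,4-dimethoxy-5-(triisopropylsilyloxy)phenyl][3-methoxy-4-(methoxymethoxy)phenyl]methanol | COCOc1ccc(C(O)c2cc(O[Si](C(C)C)(C(C)C)C(C)C)c(OC)c(OC)c2CC=C)cc1OC | intermediate
11 | rac-[2-allyl-3,4-dimethoxy-5-(triisopropylsilyloxy)phenyl][3-methoxy-4-(methoxymethoxy)phenyl]methyl methyl ether | COCOc1ccc(C(OC)c2cc(O[Si](C(C)C)(C(C)C)C(C)C)c(OC)c(OC)c2CC=C)cc1OC | intermediate
12 | 3-(2-{methoxy[3-methoxy-4-(methoxymethoxy)phenyl]methyl}-5,6-dimethoxy-4-(triisopropylsilyloxy)phenyl)propane-1,2-diol, diastereomer mixture (formed in the flask) | COCOc1ccc(C(OC)c2cc(O[Si](C(C)C)(C(C)C)C(C)C)c(OC)c(OC)c2CC(O)CO)cc1OC | intermediate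
13 | 2-(2-{methoxy[3-methoxy-4-(methoxymethoxy)phenyl]methyl}-5,6-dimethoxy-4-(triisopropylsilyloxy)phenyl)acetaldehyde, racemic | COCOc1ccc(C(OC)c2cc(O[Si](C(C)C)(C(C)C)C(C)C)c(OC)c(OC)c2CC=O)cc1OC | intermediate
14 | nitromethane | C[N+](=O)[O-] | starting material
15 | 1-(2-{methoxy[3-methoxy-4-(methoxymethoxy)phenyl]methyl}-5,6-dimethoxy-4-(triisopropylsilyloxy)phenyl)-3-nitropropan-2-ol, diastereomer mixture | COCOc1ccc(C(OC)c2cc(O[Si](C(C)C)(C(C)C)C(C)C)c(OC)c(OC)c2CC(O)C[N+](=O)[O-])cc1OC | intermediate
16 | methanesulfonate of 15 (formed in the flask) | COCOc1ccc(C(OC)c2cc(O[Si](C(C)C)(C(C)C)C(C)C)c(OC)c(OC)c2CC(OS(C)(=O)=O)C[N+](=O)[O-])cc1OC | intermediate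
17 | 1-{methoxy[3-methoxy-4-(methoxymethoxy)phenyl]methyl}-3,4-dimethoxy-2-[(E)-3-nitroprop-2-en-1-yl]-5-(triisopropylsilyloxy)benzene, racemic at C1 | COCOc1ccc(C(OC)c2cc(O[Si](C(C)C)(C(C)C)C(C)C)c(OC)c(OC)c2C/C=C/[N+](=O)[O-])cc1OC | intermediate
18 | 4-({3,4-dimethoxy-2-[(E)-3-nitroprop-2-en-1-yl]-5-(triisopropylsilyloxy)phenyl}(methoxy)methyl)-2-methoxyphenol, racemic at C1 | COc1cc(C(OC)c2cc(O[Si](C(C)C)(C(C)C)C(C)C)c(OC)c(OC)c2C/C=C/[N+](=O)[O-])ccc1O | intermediate
19 | acetaldehyde | CC=O | starting material
20 | (3S)-4-{2-[(4-hydroxy-3-methoxyphenyl)(methoxy)methyl]-5,6-dimethoxy-4-(triisopropylsilyloxy)phenyl}-3-(nitromethyl)butanal, C1 epimers (formed in the flask) | COc1cc(C(OC)c2cc(O[Si](C(C)C)(C(C)C)C(C)C)c(OC)c(OC)c2C[C@H](C[N+](=O)[O-])CC=O)ccc1O | intermediate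
21 | (3S)-4-{5,6-dimethoxy-2-[(3-methoxy-4-oxocyclohexa-2,5-dien-1-ylidene)methyl]-4-(triisopropylsilyloxy)phenyl}-3-(nitromethyl)butanal, the p-quinone methide (formed in the flask) | COC1=CC(=Cc2cc(O[Si](C(C)C)(C(C)C)C(C)C)c(OC)c(OC)c2C[C@H](C[N+](=O)[O-])CC=O)C=CC1=O | intermediate
22 | (1R,2S,3S)-1-(4-hydroxy-3-methoxyphenyl)-5,6-dimethoxy-3-(nitromethyl)-7-(triisopropylsilyloxy)-1,2,3,4-tetrahydronaphthalene-2-carbaldehyde (aryl, formyl and nitromethyl all trans) | COc1cc([C@@H]2c3cc(O[Si](C(C)C)(C(C)C)C(C)C)c(OC)c(OC)c3C[C@H](C[N+](=O)[O-])[C@H]2C=O)ccc1O | intermediate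
23 | [(1R,2S,3S)-1-(4-hydroxy-3-methoxyphenyl)-5,6-dimethoxy-3-(nitromethyl)-7-(triisopropylsilyloxy)-1,2,3,4-tetrahydronaphthalen-2-yl]methanol | COc1cc([C@@H]2c3cc(O[Si](C(C)C)(C(C)C)C(C)C)c(OC)c(OC)c3C[C@H](C[N+](=O)[O-])[C@H]2CO)ccc1O | intermediate
24 | (5R,6S,7S)-5-(4-hydroxy-3-methoxyphenyl)-6-(hydroxymethyl)-3,4-dimethoxy-7-(nitromethyl)-5,6,7,8-tetrahydronaphthalen-2-ol | COc1cc([C@@H]2c3cc(O)c(OC)c(OC)c3C[C@H](C[N+](=O)[O-])[C@H]2CO)ccc1O | intermediate
25 | trisodium salt of 24: nitronate at C9′ and both phenoxides (formed in the flask) | [Na+].[Na+].[Na+].COc1cc([C@@H]2c3cc([O-])c(OC)c(OC)c3C[C@H](C=[N+]([O-])[O-])[C@H]2CO)ccc1[O-] | intermediate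
26 | lactol of the C3 formyl group with the C2 hydroxymethyl group, tetralin core (1R,2S,3S), trans ring fusion, anomer mixture | COc1cc([C@@H]2c3cc(O)c(OC)c(OC)c3C[C@H](C(O)OC4)[C@H]24)ccc1O | intermediate
27 | [(1R,2S,3S)-7-hydroxy-1-(4-hydroxy-3-methoxyphenyl)-5,6-dimethoxy-1,2,3,4-tetrahydronaphthalene-2,3-diyl]dimethanol | COc1cc([C@@H]2c3cc(O)c(OC)c(OC)c3C[C@H](CO)[C@H]2CO)ccc1O | target

**Totals**

Total step count: 14. Longest linear sequence: 13 steps (steps 1, 2 and 4–14, from compound 1); step 3 is the side branch from 7.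

**Steps most likely to fail**

1. Step 10. What may go wrong: ionisation of the benzhydryl ether outpaces the tethered enamine, so the quinone methide is captured between molecules (oligomerisation, residual acetaldehyde enamine) instead of closing ring B. The fallback sets out from 17 and comes back at 22, making the two bonds in separate, isolated stages. The acetaldehyde Michael addition (same catalyst, 1,4-dioxane) is run on MOM ether 17, in which no quinone methide can arise, to give (3S)-3-(nitromethyl)-4-G-butanal F1. HCl in MeOH then removes the MOM group and stores the aldehyde as its dimethyl acetal, giving 4-{[2-((2S)-4,4-dimethoxy-2-(nitromethyl)butyl)-3,4-dimethoxy-5-(triisopropylsilyloxy)phenyl](methoxy)methyl}-2-methoxyphenol F2. Finally pyrrolidine (20 mol %) and CF3CO2H in wet CH2Cl2 at high dilution should hydrolyse the acetal and close ring B by SN1-type intramolecular α-alkylation of the aldehyde, with equilibration to the all-trans aldehyde 22.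

2. Step 2. What may go wrong: metalation at the wrong ortho position (next to the silyl ether), or incomplete lithiation with addition of n-BuLi to the masked formyl group. The fallback sets out from allyl bromide 3 and comes back at 6, placing the allyl group by an aromatic Claisen rearrangement whose regiochemistry is dictated by the ring substitution.
   - Commercial methyl 3,5-dihydroxy-4-methoxybenzoate F3 is mono-silylated (TIPSCl, imidazole; statistical, diol recycled) to methyl 3-hydroxy-4-methoxy-5-(triisopropylsilyloxy)benzoate F4.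
   - O-Allylation with 3 (K2CO3, acetone) gives methyl 3-(allyloxy)-4-methoxy-5-(triisopropylsilyloxy)benzoate F5.
   - Heating (N,N-diethylaniline, 190 °C) should move the allyl group to the only free ortho carbon, giving methyl 2-allyl-3-hydroxy-4-methoxy-5-(triisopropylsilyloxy)benzoate F6.
   - Methylation (MeI, K2CO3, acetone) gives methyl 2-allyl-3,4-dimethoxy-5-(triisopropylsilyloxy)benzoate F7.
   - i-Bu2AlH reduction gives [2-allyl-3,4-dimethoxy-5-(triisopropylsilyloxy)phenyl]methanol F8, and MnO2 oxidation returns to the route at 6.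

3. Step 8. What may go wrong: base-induced migration of the C3=C9′ double bond into conjugation with ring A (allylic nitro isomer) during elimination or work-up. The fallback sets out from 11 and comes back at 17: radical nitration of the terminal alkene of 11 with AgNO2 and TEMPO (4 Å molecular sieves, 1,2-dichloroethane, 70 °C). This adds NO2 to the terminal carbon and removes hydrogen without any base, so it should give (E)-nitroalkene 17 directly, bypassing 13 and 15. It makes no new compound (F0).

**Further compounds**

F1 | step 10 | (3S)-4-(2-{methoxy[3-methoxy-4-(methoxymethoxy)phenyl]methyl}-5,6-dimethoxy-4-(triisopropylsilyloxy)phenyl)-3-(nitromethyl)butanal | COCOc1ccc(C(OC)c2cc(O[Si](C(C)C)(C(C)C)C(C)C)c(OC)c(OC)c2C[C@H](C[N+](=O)[O-])CC=O)cc1OC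
F2 | step 10 | 4-{[2-((2S)-4,4-dimethoxy-2-(nitromethyl)butyl)-3,4-dimethoxy-5-(triisopropylsilyloxy)phenyl](methoxy)methyl}-2-methoxyphenol | COc1cc(C(OC)c2cc(O[Si](C(C)C)(C(C)C)C(C)C)c(OC)c(OC)c2C[C@H](C[N+](=O)[O-])CC(OC)OC)ccc1O
F3 | step 2 | methyl 3,5-dihydroxy-4-methoxybenzoate | COC(=O)c1cc(O)c(OC)c(O)c1
F4 | step 2 | methyl 3-hydroxy-4-methoxy-5-(triisopropylsilyloxy)benzoate | COC(=O)c1cc(O)c(OC)c(O[Si](C(C)C)(C(C)C)C(C)C)c1
F5 | step 2 | methyl 3-(allyloxy)-4-methoxy-5-(triisopropylsilyloxy)benzoate | COC(=O)c1cc(OCC=C)c(OC)c(O[Si](C(C)C)(C(C)C)C(C)C)c1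
F6 | step 2 | methyl 2-allyl-3-hydroxy-4-methoxy-5-(triisopropylsilyloxy)benzoate | COC(=O)c1cc(O[Si](C(C)C)(C(C)C)C(C)C)c(OC)c(O)c1CC=C
F7 | step 2 | methyl 2-allyl-3,4-dimethoxy-5-(triisopropylsilyloxy)benzoate | COC(=O)c1cc(O[Si](C(C)C)(C(C)C)C(C)C)c(OC)c(OC)c1CC=C
F8 | step 2 | [2-allyl-3,4-dimethoxy-5-(triisopropylsilyloxy)phenyl]methanol | OCc1cc(O[Si](C(C)C)(C(C)C)C(C)C)c(OC)c(OC)c1CC=C
F0 | step 8 | none | none
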